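**Retrosynthetic overview**

- Numbering (daucane): C1 quaternary fusion carbon, C2 and C3 ring CH2, C4 isopropyl carbinol carbon, C5 fusion CH, C6 aroyloxy CH, C7 CH2, C8=C9 ring alkene, C10 isovaleryloxy CH. Ring A is the seven-membered ring and ring B the five-membered ring.
- End game: free the phenol, esterify O6, turn a C4 pinacol boronate into the C4 hydroxyl (retention), and reduce a C6 ketone to the C6 alcohol (hydride from the convex face).
- Key disconnection: ring B is cut at C2-C3 and C4-C5 into a cyclopropane-fused cycloheptenone (three-membered ring C1-C2-C5 next to the C6 carbonyl) and 1-isopropylvinyl pinacol boronate. A samarium ketyl radical-relay (3+2) cycloaddition joins them.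
- Enabling feature: O6 sits on the carbon next to C5. A C6 ketone therefore makes C5 an enolate carbon and, through the strained C2-C5 bond, makes C2 a radical. Boron on C4 makes the C3=C4 partner a radical acceptor and is the masked O4, which solves the polarity mismatch of the odd-membered ring B.
- Ring order: first the cyclopropane plus a temporary gamma-lactone (O10-C6 tether, intramolecular carbene addition to a resolved dienol ester), then ring A by ring-closing metathesis at C8=C9, then ring B in the key step at the expense of the cyclopropane.

Key step: step 11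

Assumption: the hydroxy ketone formed in step 8 is written in its open form, although it should rest mainly as the cyclic hemiketal with which it equilibrates; the locants C1 to C10 of the overview are used throughout.

**Route**

Step 1
Reactants: 1 3-methylbutan-2-one
Product: 2 3-methylbut-1-en-2-yl trifluoromethanesulfonate
Conditions: LiN(iPr)2, THF, -78 °C; PhNTf2, -78 °C to rt
Reagents that add atoms: N-phenylbis(trifluoromethanesulfonimide), O=S(=O)(N(c1ccccc1)S(=O)(=O)C(F)(F)F)C(F)(F)F
Why: Kinetic deprotonation at the unhindered methyl group followed by O-sulfonylation of the less substituted lithium enolate (enol triflate synthesis) should fix the terminal alkene, and no stereocentre is formed.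

Step 2
Reactants: 2 3-methylbut-1-en-2-yl trifluoromethanesulfonate; 3 bis(pinacolato)diboron
Product: 4 2-(3-methylbut-1-en-2-yl)-4,4,5,5-tetramethyl-1,3,2-dioxaborolane
Conditions: PdCl2(PPh3)2 (3 mol %), PPh3 (6 mol %), KOPh, toluene, 50 °C
Reagents that add atoms: none
Why: Miyaura borylation of an alkenyl triflate (oxidative addition to zerovalent palladium, transmetalation with phenoxide-activated diboron, reductive elimination) replaces C-O by C-B without moving the double bond.

Step 3
Reactants: 5 methacrolein; 6 vinylmagnesium bromide
Product: 7 racemic 2-methylpenta-1,4-dien-3-ol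
Conditions: THF, -78 °C to 0 °C; aq NH4Cl
Reagents that add atoms: none
Why: Grignard 1,2-addition to the enal carbonyl gives the racemic bis-allylic alcohol that already holds C9, C10, C1, C2 and the C1 methyl group.

Step 4
Reactants: 7 racemic 2-methylpenta-1,4-dien-3-ol
Product: 8 (S)-2-methylpenta-1,4-dien-3-ol
Conditions: Candida antarctica lipase B (immobilised, Novozym 435), vinyl acetate (0.6 equiv), MTBE, 30 °C, stopped slightly beyond half conversion; chromatography
Reagents that add atoms: none
Why: Lipase-catalysed kinetic resolution by irreversible transesterification: by the empirical size rule for secondary alcohols the (R)-enantiomer (isopropenyl in the large pocket, vinyl in the medium pocket) should be acetylated faster, so that the unreacted (S)-alcohol, which carries the C10 configuration of the target, is recovered.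

Step 5
Reactants: 8 (S)-2-methylpenta-1,4-dien-3-ol; 9 bromoacetyl bromide
Product: 10 (S)-2-methylpenta-1,4-dien-3-yl bromoacetate
Conditions: NaHCO3, MeCN, 0 °C
Reagents that add atoms: none
Why: O-acylation with an acid bromide under bicarbonate buffering touches only the O-H bond, so that C10 keeps its configuration.

Step 6
Reactants: 10 (S)-2-methylpenta-1,4-dien-3-yl bromoacetate
Product: 11 (S)-2-methylpenta-1,4-dien-3-yl diazoacetate
Conditions: TsNHNHTs (2 equiv), DBU (5 equiv), THF, 0 °C
Reagents that add atoms: N,N'-ditosylhydrazine, Cc1ccc(cc1)S(=O)(=O)NNS(=O)(=O)c1ccc(C)cc1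
Why: Diazoacetate synthesis from a bromoacetate: N-alkylation of the ditosylhydrazine followed by base-induced loss of two sulfinate ions leaves the diazo group, and the mild conditions spare both alkenes and C10.

Step 7
Reactants: 11 (S)-2-methylpenta-1,4-dien-3-yl diazoacetate
Product: 12 (1S,4S,5R)-4-ethenyl-5-methyl-3-oxabicyclo[3.1.0]hexan-2-one (vinyl group anti to the cyclopropane CH2)
Conditions: Rh2(MPPIM)4, dirhodium tetrakis[methyl 2-oxo-1-(3-phenylpropanoyl)imidazolidine-4-carboxylate] (1 mol %) as the single enantiomer matched to 11, CH2Cl2, reflux, slow addition of 11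
Reagents that add atoms: none
Why: Intramolecular cyclopropanation of an allylic diazoacetate by a chiral dirhodium carboxamidate carbene: the ester tether forces C6 and C10 cis on the new three-membered ring, the electrophilic carbene should prefer the more electron-rich isopropenyl group over the vinyl group, and the catalyst enantiomer matched to the (S)-carbinol should attack the alkene face that puts the vinyl group anti to the cyclopropane CH2, which sets C1 (R) and C5 (S).

Step 8
Reactants: 12 (1S,4S,5R)-4-ethenyl-5-methyl-3-oxabicyclo[3.1.0]hexan-2-one; 13 2-methylallylmagnesium chloride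
Product: 14 1-{(1S,2R)-2-[(1S)-1-hydroxyprop-2-enyl]-2-methylcyclopropyl}-3-methylbut-3-en-1-one
Conditions: 13 (1.1 equiv), THF, -78 °C; aq NH4Cl at -78 °C
Reagents that add atoms: none
Why: Single addition of an allylic Grignard reagent to a gamma-lactone: the magnesium hemiketal alkoxide should persist at low temperature until the cold quench, so that no ketone is exposed to the reagent, and no stereocentre is touched.

Step 9
Reactants: 14 1-{(1S,2R)-2-[(1S)-1-hydroxyprop-2-enyl]-2-methylcyclopropyl}-3-methylbut-3-en-1-one; 15 isovaleric anhydride
Product: 16 (1S)-1-[(1R,2S)-1-methyl-2-(3-methylbut-3-enoyl)cyclopropyl]prop-2-enyl 3-methylbutanoate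
Conditions: 15 (1.5 equiv), DMAP (0.2 equiv), pyridine, CH2Cl2, 0 °C to rt
Reagents that add atoms: none
Why: DMAP-catalysed acyl transfer should drain the open tautomer through its secondary C10 hydroxyl, because the tertiary hemiketal hydroxyl is acylated far more slowly and a pseudo-ester formed there would itself be an acyl donor, and C10 keeps its configuration since only the O-H bond reacts.

Step 10
Reactants: 16 (1S)-1-[(1R,2S)-1-methyl-2-(3-methylbut-3-enoyl)cyclopropyl]prop-2-enyl 3-methylbutanoate
Product: 17 (1S,6S,7R)-4,7-dimethyl-2-oxobicyclo[5.1.0]oct-4-en-6-yl 3-methylbutanoate (O10 syn to the cyclopropane CH2)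
Conditions: second-generation Grubbs catalyst, (1,3-dimesitylimidazolidin-2-ylidene)(PCy3)Cl2Ru=CHPh (5 mol %), CH2Cl2 (0.003 M), reflux
Reagents that add atoms: none
Why: Ring-closing metathesis: the cis-disubstituted cyclopropane holds the vinyl and methallyl groups close, loss of ethene drives the closure of ring A, and the new trisubstituted C8=C9 alkene can only be Z in a seven-membered ring.

Step 11
Reactants: 17 (1S,6S,7R)-4,7-dimethyl-2-oxobicyclo[5.1.0]oct-4-en-6-yl 3-methylbutanoate; 4 2-(3-methylbut-1-en-2-yl)-4,4,5,5-tetramethyl-1,3,2-dioxaborolane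
Product: 20 boronate ketone (1R,4R,5S,10S)-10-(3-methylbutanoyloxy)-4-(pinacolatoboryl)dauc-8-en-6-one, via samarium enolate radical 18 (not isolated), via alpha-boryl radical 19 (not isolated)
Conditions: 4 (4 equiv), SmI2 (0.2 equiv), Sm powder (0.2 equiv), THF (0.1 M), 55 °C, argon
Reagents that add atoms: none
Why: Proposed new method: SmI2 (divalent samarium) transfers one electron to the C6 ketone, the ketyl opens the external C2-C5 cyclopropane bond to the primary C2 radical and trivalent samarium enolate 18, the nucleophilic radical adds to the CH2 end of the acceptor alkene 4 (C2-C3 bond), the alpha-boryl radical 19 attacks C5 of the enolate (C4-C5 bond) and the new ketyl hands its electron back, so that the metal is a catalyst and Sm powder only returns stray trivalent samarium to the cycle. The closest known reaction type is the SmI2-catalysed radical-relay formal (3+2) cycloaddition of alkyl and bicyclic cyclopropyl ketones with styrenes, alkynes and enynes; new are the 1,1-disubstituted alkenyl boronate as partner and the bicyclo[5.1.0]octenone as substrate, and the extension rests on the known Giese-type addition of alkyl radicals to alkenyl boronates. Ring B closes in the 5-exo-trig mode (C4 radical onto the C5=C6 enolate) while the three-membered ring is consumed. C5, flattened in 18, is rebuilt under control of the tether: C2 hangs from C1 on the face of ring A opposite to the C1 methyl group, C4 can reach C5 only from that face, and H5 therefore ends syn to the methyl group (cis fusion). C4 is controlled by the shape of 19: conjugation with the empty boron orbital holds the dioxaborolane coplanar with the radical centre, this long flat group cannot lie under C6 and its iodide- and THF-laden samarium alkoxide, and it should therefore point outward (syn to H5), which leaves the isopropyl group, able to turn its C-H bond inward, on the concave side next to C6. The step needs electron transfer to the ketone only (ester, alkenes and boronate are inert to SmI2 in THF without additives), external instead of internal (C1-C5) bond cleavage (secured by the better overlap of the external bond with the ketyl orbital and by the reversibility of ring opening) and radical capture faster than hydrogen abstraction from THF (secured by the polarity-matched acceptor used in excess).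

Step 12
Reactants: 20 boronate ketone
Product: 21 hydroxy boronate (1R,4R,5S,6R,10S)-6-hydroxy-4-(pinacolatoboryl)dauc-8-en-10-yl 3-methylbutanoate
Conditions: NaBH4, MeOH/THF, -20 °C to 0 °C
Reagents that add atoms: none
Why: Borohydride reduction under steric approach control: the concave face of the C6 carbonyl is covered by ring B and the C4 isopropyl group, so that hydride should arrive from the convex face (the side of H5 and the C1 methyl group) and give the (6R)-alcohol, while ester and boronate stay untouched.

Step 13
Reactants: 21 hydroxy boronate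
Product: 22 diol (1R,4S,5S,6R,10S)-4,6-dihydroxydauc-8-en-10-yl 3-methylbutanoate
Conditions: NaBO3·4H2O (5 equiv), THF/H2O 1:1, rt
Reagents that add atoms: sodium perborate, [Na+].[O-]OB=O
Why: Oxidation of a tertiary alkyl boronic ester: the 1,2-shift of C4 from boron to oxygen proceeds with retention, so that the configuration set in step 11 becomes that of the C4 hydroxyl, and the mild pH of perborate should spare the isovalerate and the alkene.

Step 14
Reactants: 22 diol; 23 4-[(tert-butyldimethylsilyl)oxy]benzoic acid
Product: 24 (1R,4S,5S,6R,10S)-4-hydroxy-10-(3-methylbutanoyloxy)dauc-8-en-6-yl 4-[(tert-butyldimethylsilyl)oxy]benzoate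
Conditions: 23 (2 equiv), EDC·HCl, DMAP, CH2Cl2, rt to 40 °C
Reagents that add atoms: none
Why: Steglich esterification acylates only the secondary C6 hydroxyl, because the tertiary C4 hydroxyl is inert under these conditions, and C6 keeps its configuration since the C-O bond is not broken.

Step 15
Reactants: 24 silyl-protected diester
Product: 25 target, (1R,4S,5S,6R,10S)-4-hydroxy-10-(3-methylbutanoyloxy)dauc-8-en-6-yl 4-hydroxybenzoate
Conditions: TBAF, AcOH (1:1), THF, 0 °C
Reagents that add atoms: none
Why: Fluoride cleavage of an aryl silyl ether is fast at low temperature because phenoxide is a good leaving group, and the acetic acid buffer should prevent ester cleavage or acyl migration, so that no stereocentre is touched.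

**Compound list**

1 | 3-methylbutan-2-one | CC(=O)C(C)C | starting material
2 | 3-methylbut-1-en-2-yl trifluoromethanesulfonate | C=C(OS(=O)(=O)C(F)(F)F)C(C)C | intermediate
3 | bis(pinacolato)diboron | CC1(C)OB(OC1(C)C)B1OC(C)(C)C(C)(C)O1 | starting material
4 | 2-(3-methylbut-1-en-2-yl)-4,4,5,5-tetramethyl-1,3,2-dioxaborolane | C=C(B1OC(C)(C)C(C)(C)O1)C(C)C | intermediate
5 | methacrolein | CC(=C)C=O | starting material
6 | vinylmagnesium bromide | C=C[Mg]Br | starting material
7 | racemic 2-methylpenta-1,4-dien-3-ol | C=CC(O)C(C)=C | intermediate
8 | (S)-2-methylpenta-1,4-dien-3-ol | C=C[C@H](O)C(C)=C | intermediate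
9 | bromoacetyl bromide | BrCC(=O)Br | starting material
10 | (S)-2-methylpenta-1,4-dien-3-yl bromoacetate | C=C[C@H](OC(=O)CBr)C(C)=C | intermediate
11 | (S)-2-methylpenta-1,4-dien-3-yl diazoacetate | C=C[C@H](OC(=O)C=[N+]=[N-])C(C)=C | intermediate
12 | (1S,4S,5R)-4-ethenyl-5-methyl-3-oxabicyclo[3.1.0]hexan-2-one | C=C[C@@H]1OC(=O)[C@H]2C[C@@]12C | intermediate
13 | 2-methylallylmagnesium chloride | CC(=C)C[Mg]Cl | starting material
14 | 1-{(1S,2R)-2-[(1S)-1-hydroxyprop-2-enyl]-2-methylcyclopropyl}-3-methylbut-3-en-1-one | C=C[C@H](O)[C@]1(C)C[C@@H]1C(=O)CC(C)=C | intermediate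
15 | isovaleric anhydride | CC(C)CC(=O)OC(=O)CC(C)C | starting material
16 | (1S)-1-[(1R,2S)-1-methyl-2-(3-methylbut-3-enoyl)cyclopropyl]prop-2-enyl 3-methylbutanoate | C=C[C@H](OC(=O)CC(C)C)[C@]1(C)C[C@@H]1C(=O)CC(C)=C | intermediate
17 | (1S,6S,7R)-4,7-dimethyl-2-oxobicyclo[5.1.0]oct-4-en-6-yl 3-methylbutanoate | CC1=C[C@H](OC(=O)CC(C)C)[C@]2(C)C[C@@H]2C(=O)C1 | intermediate
18 | samarium enolate radical (C2 primary radical, C5=C6 diiodosamarium enolate) | CC1=C[C@H](OC(=O)CC(C)C)[C@](C)([CH2])C=C(O[Sm](I)I)C1 | intermediate
19 | alpha-boryl radical (C2-C3 bond formed, radical at C4) | CC1=C[C@H](OC(=O)CC(C)C)[C@](C)(CC[C](C(C)C)B2OC(C)(C)C(C)(C)O2)C=C(O[Sm](I)I)C1 | intermediate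
20 | (1R,4R,5S,10S)-10-(3-methylbutanoyloxy)-4-(pinacolatoboryl)dauc-8-en-6-one | CC1=C[C@H](OC(=O)CC(C)C)[C@]2(C)CC[C@](B3OC(C)(C)C(C)(C)O3)(C(C)C)[C@@H]2C(=O)C1 | intermediate
21 | (1R,4R,5S,6R,10S)-6-hydroxy-4-(pinacolatoboryl)dauc-8-en-10-yl 3-methylbutanoate | CC1=C[C@H](OC(=O)CC(C)C)[C@]2(C)CC[C@](B3OC(C)(C)C(C)(C)O3)(C(C)C)[C@@H]2[C@H](O)C1 | intermediate
22 | (1R,4S,5S,6R,10S)-4,6-dihydroxydauc-8-en-10-yl 3-methylbutanoate | CC1=C[C@H](OC(=O)CC(C)C)[C@]2(C)CC[C@](O)(C(C)C)[C@@H]2[C@H](O)C1 | intermediate
23 | 4-[(tert-butyldimethylsilyl)oxy]benzoic acid | CC(C)(C)[Si](C)(C)Oc1ccc(cc1)C(=O)O | starting material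
24 | (1R,4S,5S,6R,10S)-4-hydroxy-10-(3-methylbutanoyloxy)dauc-8-en-6-yl 4-[(tert-butyldimethylsilyl)oxy]benzoate | CC1=C[C@H](OC(=O)CC(C)C)[C@]2(C)CC[C@](O)(C(C)C)[C@@H]2[C@H](OC(=O)c2ccc(O[Si](C)(C)C(C)(C)C)cc2)C1 | intermediate
25 | (1R,4S,5S,6R,10S)-4-hydroxy-10-(3-methylbutanoyloxy)dauc-8-en-6-yl 4-hydroxybenzoate | CC1=C[C@H](OC(=O)CC(C)C)[C@]2(C)CC[C@](O)(C(C)C)[C@@H]2[C@H](OC(=O)c2ccc(O)cc2)C1 | target

**Summary**

Total step count: 15. Longest linear sequence: 13 steps (steps 3 to 15).

**Steps most likely to fail**

1. Step 11. Three processes could defeat it.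
   - The closure of radical 19 may show poor facial selectivity at C4.
   - The internal C1-C5 bond may open instead of the external one.
   - Hydrogen abstraction from the solvent may outrun capture by 4.

   The fallback sets out from 17 and comes back at 22. It moves the C4-O bond formation behind the annulation. Compound 17 is coupled with 3-methylbut-1-yne under the same SmI2/Sm catalysis, the alkyne variant of the relay being a known reaction type, to give the cyclopentene ketone F1. NaBH4 reduction from the convex face gives the allylic-type alcohol F2. Mukaiyama hydration (Co(acac)2, PhSiH3, O2, iPrOH) of the less hindered C3=C4 alkene then gives 22. Hydrogen atom transfer to C3 leaves a planar C4 radical that O2 should capture from the convex face, so that C4 no longer depends on the ring closure. The C8=C9 alkene is shielded by the neighbouring acyloxy-bearing C10 and the quaternary C1.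

2. Step 7. The carbene may add to the vinyl group, or it may add in part to the wrong face of the isopropenyl group.

   The fallback sets out from 6 and comes back at 12. It replaces carbene delivery by substrate-controlled conjugate addition.
   - Purchased 5-hydroxy-4-methylfuran-2(5H)-one is treated with two equivalents of 6 and then with acid to give racemic 4-methyl-5-vinylfuran-2(5H)-one F3.
   - Corey-Chaykovsky cyclopropanation with dimethylsulfoxonium methylide should add to C1 anti to the vinyl group and give the racemic lactone F4.
   - Aminolysis with (S)-1-phenylethylamine and AlMe3 gives two diastereomeric hydroxy amides. The one with the configuration of 12, hydroxy amide F5, is separated by chromatography.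
   - Acid-catalysed relactonisation (TsOH, toluene, heat) of F5 gives 12.

3. Step 9. Acylation may stall at the cyclic hemiketal, or the base may move the methallyl double bond into conjugation with the ketone.

   The fallback sets out from 12 and comes back at 16. It builds the ketone only after O10 has been esterified.
   - Compound 12 is opened with MeNH(OMe)·HCl and AlMe3 to the hydroxy Weinreb amide F6, which cannot form a hemiketal.
   - Acylation with 15 and DMAP gives the ester amide F7.
   - Cp2Zr(H)Cl (Schwartz reagent) reduces the amide to the aldehyde F8 and should leave the ester intact.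
   - Barbier addition of 3-bromo-2-methylpropene with indium metal in aqueous THF gives the homoallylic alcohol F9 as an inconsequential epimer mixture.
   - Dess-Martin oxidation of F9 gives 16.

**Further compounds**

F1 | step 11 | (1R,5S,10S)-10-(3-methylbutanoyloxy)dauca-3,8-dien-6-one (cyclopentene ketone) | CC1=C[C@H](OC(=O)CC(C)C)[C@]2(C)CC=C(C(C)C)[C@@H]2C(=O)C1
F2 | step 11 | (6R)-alcohol of F1, 6-hydroxydauca-3,8-dien-10-yl 3-methylbutanoate | CC1=C[C@H](OC(=O)CC(C)C)[C@]2(C)CC=C(C(C)C)[C@@H]2[C@H](O)C1
F3 | step 7 | racemic 4-methyl-5-vinylfuran-2(5H)-one | C=CC1OC(=O)C=C1C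
F4 | step 7 | racemic 4-ethenyl-5-methyl-3-oxabicyclo[3.1.0]hexan-2-one (relative configuration of 12, one enantiomer drawn) | C=C[C@@H]1OC(=O)[C@H]2C[C@@]12C
F5 | step 7 | (1S,2R)-2-[(1S)-1-hydroxyprop-2-enyl]-2-methyl-N-[(1S)-1-phenylethyl]cyclopropanecarboxamide | C=C[C@H](O)[C@]1(C)C[C@@H]1C(=O)N[C@@H](C)c1ccccc1
F6 | step 9 | (1S,2R)-2-[(1S)-1-hydroxyprop-2-enyl]-N-methoxy-N,2-dimethylcyclopropanecarboxamide | C=C[C@H](O)[C@]1(C)C[C@@H]1C(=O)N(C)OC
F7 | step 9 | (1S)-1-{(1R,2S)-2-[methoxy(methyl)carbamoyl]-1-methylcyclopropyl}prop-2-enyl 3-methylbutanoate | C=C[C@H](OC(=O)CC(C)C)[C@]1(C)C[C@@H]1C(=O)N(C)OC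
F8 | step 9 | (1S)-1-[(1R,2S)-2-formyl-1-methylcyclopropyl]prop-2-enyl 3-methylbutanoate | C=C[C@H](OC(=O)CC(C)C)[C@]1(C)C[C@@H]1C=O
F9 | step 9 | (1S)-1-[(1R,2S)-2-(1-hydroxy-3-methylbut-3-enyl)-1-methylcyclopropyl]prop-2-enyl 3-methylbutanoate (carbinol epimers) | C=C[C@H](OC(=O)CC(C)C)[C@]1(C)C[C@@H]1C(O)CC(C)=C
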